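## Retrosynthetic overview

1. The hydroxyquinone is revealed last: oxidation with K2[ON(SO3)2] of a 2-alkyl-4-chloro-5-methylresorcinol, itself obtained by acid unmasking. This six-membered ring is bought as orcinol and never constructed.
2. The protected resorcinol comes from a one-pot three-component union at the carbinol carbon: a (+)-pinanediol alkenylboronate (arene–CH2–CH=C(CH3)–B), CH2Cl2 (which becomes the CH(OH) carbon) and the neopentylic Grignard reagent of the ring. Two 1,2-metallate shifts on boron are followed by C–B oxidation; the second shift makes the bond from the ring-borne CH2 to the carbinol carbon.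
3. Enabling feature: the side-chain CH(OH) carbon bears only H, O, the sp2 carbon of the C(CH3)=CH alkene and the exocyclic CH2 on the quaternary carbon of the cyclohexanone ring. A boron-bound CHCl2 carbon can therefore take up the alkenyl and the CH2 group one after the other, and that CH2 has no β-hydrogen, so its Grignard reagent is stable.
4. The alkenylboronate comes from the arylcopper of bis-MOM 4-chloroorcinol and an allylic bromide made from but-2-yn-1-ol; syn copper-catalysed protoboration fixes the alkene geometry.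
5. The ring iodide comes from the only ring that is built, the cyclohexanone, which is formed first (organocatalytic Michael addition, then aldol condensation to (S)-4-methylcyclohex-2-enone). Silylmethyl 1,4-addition/Saegusa oxidation and Me2CuLi addition/methylation then set the quaternary carbon and both CH(CH3) neighbours.

Key step: step 15

Remark: the facial sense of the diphenylprolinol ether catalyst (step 1) and of (+)-pinanediol (step 15) is taken from their established behaviour with simple aldehydes and with alkyl- and arylboronic esters; if either is found reversed, the enantiomeric catalyst or diol is used.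

## Route

Step 1
Reactants: 1 propanal; 2 but-3-en-2-one
Product: 3 (S)-2-methyl-5-oxohexanal
Conditions: (R)-2-[methoxy(diphenyl)methyl]pyrrolidine (5 mol %), ethyl 3,4-dihydroxybenzoate (20 mol %), neat, 4 °C
Reagents that add atoms: none
Why: Enamine-catalysed Michael addition of an aldehyde to an enone: the bulky diphenyl(methoxy)methyl group shields one face of the (E)-enamine of propanal, so the enone is attacked from the open face and the α-methyl centre is set as (S).

Step 2
Reactants: 3 (S)-2-methyl-5-oxohexanal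
Product: 4 (S)-4-methylcyclohex-2-en-1-one
Conditions: LiOH·H2O (cat.), i-PrOH, 0 °C → rt
Reagents that add atoms: none
Why: Intramolecular aldol condensation (6-enolexo-exo-trig addition of the methyl ketone enolate to the aldehyde, then dehydration) closes the cyclohexenone ring; the methyl-bearing centre becomes the γ-carbon and the mild catalytic base is chosen to leave it untouched.

Step 3
Reactants: 4 (S)-4-methylcyclohex-2-en-1-one
Product: 5 {[(3R,4S)-3-{[dimethyl(phenyl)silyl]methyl}-4-methylcyclohex-1-en-1-yl]oxy}trimethylsilane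
Conditions: PhMe2SiCH2MgCl (from PhMe2SiCH2Cl and Mg, THF), CuBr·SMe2 (10 mol %), TMSCl, THF, −78 °C; Et3N, pentane work-up
Reagents that add atoms: (dimethylphenylsilyl)methylmagnesium chloride, C[Si](C)(C[Mg]Cl)c1ccccc1; chlorotrimethylsilane, C[Si](C)(C)Cl
Why: Copper-catalysed 1,4-addition of a silylmethyl Grignard reagent, accelerated and trapped by TMSCl, gives the regiodefined silyl enol ether; the new centre forms trans to the methyl group but is destroyed in step 4, so its configuration is irrelevant.

Step 4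
Reactants: 5 {[(3R,4S)-3-{[dimethyl(phenyl)silyl]methyl}-4-methylcyclohex-1-en-1-yl]oxy}trimethylsilane
Product: 6 (S)-3-{[dimethyl(phenyl)silyl]methyl}-4-methylcyclohex-2-en-1-one
Conditions: Pd(OAc)2 (1.05 equiv), MeCN, rt
Reagents that add atoms: none
Why: Saegusa–Ito oxidation: the palladium enolate formed from the silyl enol ether undergoes β-hydride elimination and restores the enone, which now carries the silylmethyl group on its β-carbon.

Step 5
Reactants: 6 (S)-3-{[dimethyl(phenyl)silyl]methyl}-4-methylcyclohex-2-en-1-one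
Product: 8 (2R,3S,4S)-3-{[dimethyl(phenyl)silyl]methyl}-2,3,4-trimethylcyclohexan-1-one, via lithium enolate 7 (not isolated)
Conditions: Me2CuLi (from MeLi and CuI), Et2O, −30 → 0 °C; then MeI, HMPA, THF, 0 °C → rt
Reagents that add atoms: lithium dimethylcuprate, [Li+].C[Cu-]C; iodomethane, CI
Why: Conjugate addition–enolate alkylation with Me2CuLi (the classic route to 2,3,3-trimethylcyclohexanone): the cuprate adds axially anti to the pseudoaxial 4-methyl group and sets the quaternary carbon, and iodomethane then attacks enolate 7 axially on the face opposite the pseudoaxial silylmethyl group, a path free of a 1,3-diaxial contact with the 4-methyl group, which places the 2-methyl group cis to the new quaternary methyl group.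

Step 6
Reactants: 8 (2R,3S,4S)-3-{[dimethyl(phenyl)silyl]methyl}-2,3,4-trimethylcyclohexan-1-one
Product: 10 (2R,3S,4S)-3-(hydroxymethyl)-2,3,4-trimethylcyclohexan-1-one, via fluorosilane 9 (not isolated)
Conditions: HBF4·OEt2, CH2Cl2, 0 °C → rt; then KF, KHCO3, H2O2 (30% aq), THF/MeOH, rt → 40 °C
Reagents that add atoms: hydrogen peroxide, OO
Why: Fleming–Tamao oxidation: protodesilylation of the phenyl group gives fluorosilane 9 and peroxide then inserts oxygen into the C–Si bond, which unmasks the neopentylic primary alcohol without touching the ketone or the three stereocentres.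

Step 7
Reactants: 10 (2R,3S,4S)-3-(hydroxymethyl)-2,3,4-trimethylcyclohexan-1-one
Product: 11 (2R,3S,4S)-3-(iodomethyl)-2,3,4-trimethylcyclohexan-1-one
Conditions: I2, PPh3, imidazole, toluene, 80 °C
Reagents that add atoms: iodine, [I][I]
Why: Appel-type iodination of a primary alcohol; substitution at the neopentylic carbon is slow but is known to proceed on heating, and no stereocentre is involved.

Step 8
Reactants: 11 (2R,3S,4S)-3-(iodomethyl)-2,3,4-trimethylcyclohexan-1-one
Product: 12 (6R,7S,8S)-7-(iodomethyl)-6,7,8-trimethyl-1,4-dioxaspiro[4.5]decane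
Conditions: (TMSOCH2)2, TMSOTf (cat.), CH2Cl2, −78 → −20 °C; pyridine quench
Reagents that add atoms: 1,2-bis(trimethylsilyloxy)ethane, C[Si](C)(C)OCCO[Si](C)(C)C
Why: Noyori ketalisation under aprotic TMSOTf catalysis at low temperature protects the ketone for the organomagnesium step and avoids enolisation, so the α-methyl centre should not epimerise.

Step 9
Reactants: 13 5-methylbenzene-1,3-diol (orcinol)
Product: 14 4-chloro-5-methylbenzene-1,3-diol
Conditions: SO2Cl2 (1.0 equiv), Et2O, 0 °C
Reagents that add atoms: sulfuryl chloride, O=S(=O)(Cl)Cl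
Why: Electrophilic aromatic chlorination of a resorcinol: the carbon ortho to one hydroxyl group and para to the other is the most reactive site and less hindered than the carbon between the two hydroxyl groups.

Step 10
Reactants: 14 4-chloro-5-methylbenzene-1,3-diol
Product: 15 2-chloro-1,5-bis(methoxymethoxy)-3-methylbenzene
Conditions: MOMCl, i-Pr2NEt, CH2Cl2, 0 °C → rt
Reagents that add atoms: chloromethyl methyl ether, COCCl
Why: O-Alkylation of both phenols to methoxymethyl ethers (acetal protection), which also serve as the directing groups for the metalation in step 14.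

Step 11
Reactants: 16 but-2-yn-1-ol
Product: 17 (Z)-3-(4,4,5,5-tetramethyl-1,3,2-dioxaborolan-2-yl)but-2-en-1-ol
Conditions: B2pin2, CuCl (5 mol %), PCy3 (6 mol %), NaOt-Bu (10 mol %), MeOH (2 equiv), toluene, rt
Reagents that add atoms: bis(pinacolato)diboron, CC1(C)OB(OC1(C)C)B1OC(C)(C)C(C)(C)O1
Why: Copper-catalysed formal hydroboration of an alkyne (syn borylcupration, then protonation by methanol): boron is delivered to the alkyne carbon remote from the CH2OH group and H and B add cis, which fixes the geometry of the trisubstituted alkene.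

Step 12
Reactants: 17 (Z)-3-(4,4,5,5-tetramethyl-1,3,2-dioxaborolan-2-yl)but-2-en-1-ol
Product: 18 (+)-pinanediol (Z)-(4-hydroxybut-2-en-2-yl)boronate
Conditions: (+)-pinanediol (1.05 equiv), Et2O, rt; aqueous washes
Reagents that add atoms: (1S,2S,3R,5S)-(+)-pinanediol, C[C@@]1(O)[C@H](O)C[C@@H]2C[C@H]1C2(C)C
Why: Boronic ester transesterification, driven by the higher stability of the pinanediol ester and the removal of pinacol into water, installs the chiral director for the key step.

Step 13
Reactants: 18 (+)-pinanediol (Z)-(4-hydroxybut-2-en-2-yl)boronate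
Product: 19 (+)-pinanediol (Z)-(4-bromobut-2-en-2-yl)boronate
Conditions: CBr4, PPh3, CH2Cl2, 0 °C
Reagents that add atoms: tetrabromomethane, BrC(Br)(Br)Br
Why: Appel bromination of the primary allylic alcohol under neutral conditions; the alkenylboronic ester and the alkene geometry are not affected.

Step 14
Reactants: 15 2-chloro-1,5-bis(methoxymethoxy)-3-methylbenzene; 19 (+)-pinanediol (Z)-(4-bromobut-2-en-2-yl)boronate
Product: 22 (+)-pinanediol (Z)-{4-[3-chloro-2,6-bis(methoxymethoxy)-4-methylphenyl]but-2-en-2-yl}boronate, via aryllithium 20 (not isolated), via arylcopper 21 (not isolated)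
Conditions: 15, n-BuLi, THF, 0 °C; CuBr·SMe2 (1.1 equiv), −78 → −40 °C; then 19, −40 → 0 °C
Reagents that add atoms: none
Why: Directed ortho-metalation at the carbon between the two OMOM groups, transmetalation to copper and SN2 allylation of the arylcopper with the primary allylic bromide (the standard way to prenylated resorcinol ethers); copper keeps the aryl nucleophile away from boron and the alkene geometry is retained.

Step 15
Reactants: 22 (+)-pinanediol (Z)-{4-[3-chloro-2,6-bis(methoxymethoxy)-4-methylphenyl]but-2-en-2-yl}boronate; 23 dichloromethane; 12 (6R,7S,8S)-7-(iodomethyl)-6,7,8-trimethyl-1,4-dioxaspiro[4.5]decane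
Product: 28 (2S,3E)-5-[3-chloro-2,6-bis(methoxymethoxy)-4-methylphenyl]-3-methyl-1-[(6R,7S,8S)-6,7,8-trimethyl-1,4-dioxaspiro[4.5]decan-7-yl]pent-3-en-2-ol, via dichloromethyllithium 24 (not isolated), via α-chloro boronate 25 (not isolated), via Grignard reagent 26 (not isolated), via allylic boronate 27 (not isolated)
Conditions: CH2Cl2 (1.2 equiv), n-BuLi (1.1 equiv), THF, −100 °C; 22, −100 → 0 °C, 1 h; recool to −78 °C, add 26 (1.2 equiv; from 12, Mg, THF, 40 °C), → rt, 12 h; then NaOH (3 M aq), H2O2 (30% aq), 0 °C → rt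
Reagents that add atoms: hydrogen peroxide, OO
Why: Dichloromethyllithium 24 adds to the boron of 22 and the alkenyl group migrates from boron to carbon with loss of one chloride (first 1,2-metallate shift); Grignard reagent 26 then forms a second borate and its neopentylic CH2 migrates to the same carbon with displacement of the second chloride, which creates the CH2–CH bond that joins the two large fragments, and alkaline peroxide converts C–B into C–OH. The closest known reaction type is the Matteson homologation of pinanediol boronic esters followed by Grignard substitution and oxidation, run without isolation of the α-chloro boronic ester, as reported for aryl- and alkenylboronic esters. No ring is closed. The carbinol stereocentre is controlled by the (+)-pinanediol ester, which decides which of the two chlorides is displaced in the first shift and is expected to give the (S)-α-chloro boronate 25; the second shift is stereospecific with inversion and the oxidation proceeds with retention, so the (S)-alcohol results. The step needs attack at the α-carbon rather than at the far end of the allylic chloride, and it needs 25 to keep its configuration; both are secured because the carbon group is delivered from boron to the adjacent carbon within the borate, because 26 is added at −78 °C to the unisolated chloride in the absence of zinc or copper salts, and because the neopentylic Grignard reagent has no β-hydrogen on the quaternary ring carbon and cannot eliminate.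

Step 16
Reactants: 28 (2S,3E)-5-[3-chloro-2,6-bis(methoxymethoxy)-4-methylphenyl]-3-methyl-1-[(6R,7S,8S)-6,7,8-trimethyl-1,4-dioxaspiro[4.5]decan-7-yl]pent-3-en-2-ol
Product: 29 4-chloro-2-{(2E,4S)-4-hydroxy-3-methyl-5-[(1S,2R,6S)-1,2,6-trimethyl-3-oxocyclohexyl]pent-2-en-1-yl}-5-methylbenzene-1,3-diol
Conditions: HCl (2 M aq), MeOH/THF, rt
Reagents that add atoms: water, O
Why: Acid-catalysed acetal hydrolysis cleaves the dioxolane and both aryl MOM ethers in one operation; dilute acid at room temperature is chosen so that the allylic alcohol is not ionised and the α-methyl ketone is not enolised.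

Step 17
Reactants: 29 4-chloro-2-{(2E,4S)-4-hydroxy-3-methyl-5-[(1S,2R,6S)-1,2,6-trimethyl-3-oxocyclohexyl]pent-2-en-1-yl}-5-methylbenzene-1,3-diol
Product: 30 5-chloro-2-hydroxy-3-{(2E,4S)-4-hydroxy-3-methyl-5-[(1S,2R,6S)-1,2,6-trimethyl-3-oxocyclohexyl]pent-2-en-1-yl}-6-methylcyclohexa-2,5-diene-1,4-dione
Conditions: K2[ON(SO3)2] (2.5 equiv), KH2PO4 buffer (pH 6), acetone/H2O, 0 °C → rt
Reagents that add atoms: potassium nitrosodisulfonate, [K+].[K+].[O]N(S(=O)(=O)[O-])S(=O)(=O)[O-]
Why: Teuber oxidation with potassium nitrosodisulfonate: the phenoxyl radical is trapped at the only unsubstituted ring carbon, para to one hydroxyl group, and collapses to the 2-hydroxy-1,4-benzoquinone, as known for 2-alkylresorcinols, while the alcohol, ketone and alkene are inert.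

## Compound list

(+)-Pinanediol is (1S,2S,3R,5S)-2,6,6-trimethylbicyclo[3.1.1]heptane-2,3-diol; its boronates are the cyclic esters of that diol.

1 | propanal | CCC=O | starting material
2 | but-3-en-2-one | CC(=O)C=C | starting material
3 | (S)-2-methyl-5-oxohexanal | O=C[C@@H](C)CCC(C)=O | intermediate
4 | (S)-4-methylcyclohex-2-en-1-one | C[C@H]1CCC(=O)C=C1 | intermediate
5 | {[(3R,4S)-3-{[dimethyl(phenyl)silyl]methyl}-4-methylcyclohex-1-en-1-yl]oxy}trimethylsilane | C[C@H]1CCC(O[Si](C)(C)C)=C[C@@H]1C[Si](C)(C)c1ccccc1 | intermediate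
6 | (S)-3-{[dimethyl(phenyl)silyl]methyl}-4-methylcyclohex-2-en-1-one | C[C@H]1CCC(=O)C=C1C[Si](C)(C)c1ccccc1 | intermediate
7 | lithium (3S,4S)-3-{[dimethyl(phenyl)silyl]methyl}-3,4-dimethylcyclohex-1-en-1-olate | C[Si](C)(c1ccccc1)C[C@@]2(C)[C@@H](C)CCC(O[Li])=C2 | intermediate
8 | (2R,3S,4S)-3-{[dimethyl(phenyl)silyl]methyl}-2,3,4-trimethylcyclohexan-1-one | C[Si](C)(c1ccccc1)C[C@@]2(C)[C@@H](C)CCC(=O)[C@@H]2C | intermediate
9 | (2R,3S,4S)-3-{[fluoro(dimethyl)silyl]methyl}-2,3,4-trimethylcyclohexan-1-one | C[Si](C)(F)C[C@@]1(C)[C@@H](C)CCC(=O)[C@@H]1C | intermediate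
10 | (2R,3S,4S)-3-(hydroxymethyl)-2,3,4-trimethylcyclohexan-1-one | OC[C@@]1(C)[C@@H](C)CCC(=O)[C@@H]1C | intermediate
11 | (2R,3S,4S)-3-(iodomethyl)-2,3,4-trimethylcyclohexan-1-one | IC[C@@]1(C)[C@@H](C)CCC(=O)[C@@H]1C | intermediate
12 | (6R,7S,8S)-7-(iodomethyl)-6,7,8-trimethyl-1,4-dioxaspiro[4.5]decane | IC[C@@]1(C)[C@@H](C)CCC2(OCCO2)[C@@H]1C | intermediate
13 | 5-methylbenzene-1,3-diol (orcinol) | Cc1cc(O)cc(O)c1 | starting material
14 | 4-chloro-5-methylbenzene-1,3-diol | Cc1cc(O)cc(O)c1Cl | intermediate
15 | 2-chloro-1,5-bis(methoxymethoxy)-3-methylbenzene | Cc1cc(OCOC)cc(OCOC)c1Cl | intermediate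
16 | but-2-yn-1-ol | CC#CCO | starting material
17 | (Z)-3-(4,4,5,5-tetramethyl-1,3,2-dioxaborolan-2-yl)but-2-en-1-ol | OC/C=C(\C)B1OC(C)(C)C(C)(C)O1 | intermediate
18 | (+)-pinanediol (Z)-(4-hydroxybut-2-en-2-yl)boronate | OC/C=C(\C)B1O[C@]2(C)[C@H](O1)C[C@@H]3C[C@H]2C3(C)C | intermediate
19 | (+)-pinanediol (Z)-(4-bromobut-2-en-2-yl)boronate | BrC/C=C(\C)B1O[C@]2(C)[C@H](O1)C[C@@H]3C[C@H]2C3(C)C | intermediate
20 | [3-chloro-2,6-bis(methoxymethoxy)-4-methylphenyl]lithium | [Li]c1c(OCOC)cc(C)c(Cl)c1OCOC | intermediate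
21 | [3-chloro-2,6-bis(methoxymethoxy)-4-methylphenyl]copper | [Cu]c1c(OCOC)cc(C)c(Cl)c1OCOC | intermediate
22 | (+)-pinanediol (Z)-{4-[3-chloro-2,6-bis(methoxymethoxy)-4-methylphenyl]but-2-en-2-yl}boronate | Cc1cc(OCOC)c(C/C=C(\C)B2O[C@]3(C)[C@H](O2)C[C@@H]4C[C@H]3C4(C)C)c(OCOC)c1Cl | intermediate
23 | dichloromethane | ClCCl | starting material
24 | (dichloromethyl)lithium | [Li]C(Cl)Cl | intermediate
25 | (+)-pinanediol {(1S,2E)-1-chloro-4-[3-chloro-2,6-bis(methoxymethoxy)-4-methylphenyl]-2-methylbut-2-en-1-yl}boronate | Cc1cc(OCOC)c(C/C=C(\C)[C@@H](Cl)B2O[C@]3(C)[C@H](O2)C[C@@H]4C[C@H]3C4(C)C)c(OCOC)c1Cl | intermediate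
26 | {[(6R,7S,8S)-6,7,8-trimethyl-1,4-dioxaspiro[4.5]decan-7-yl]methyl}magnesium iodide | I[Mg]C[C@@]1(C)[C@@H](C)CCC2(OCCO2)[C@@H]1C | intermediate
27 | (+)-pinanediol {(2S,3E)-5-[3-chloro-2,6-bis(methoxymethoxy)-4-methylphenyl]-3-methyl-1-[(6R,7S,8S)-6,7,8-trimethyl-1,4-dioxaspiro[4.5]decan-7-yl]pent-3-en-2-yl}boronate | Cc1cc(OCOC)c(C/C=C(\C)[C@@H](B2O[C@]3(C)[C@H](O2)C[C@@H]4C[C@H]3C4(C)C)C[C@@]5(C)[C@@H](C)CCC6(OCCO6)[C@@H]5C)c(OCOC)c1Cl | intermediate
28 | (2S,3E)-5-[3-chloro-2,6-bis(methoxymethoxy)-4-methylphenyl]-3-methyl-1-[(6R,7S,8S)-6,7,8-trimethyl-1,4-dioxaspiro[4.5]decan-7-yl]pent-3-en-2-ol | Cc1cc(OCOC)c(C/C=C(\C)[C@@H](O)C[C@@]2(C)[C@@H](C)CCC3(OCCO3)[C@@H]2C)c(OCOC)c1Cl | intermediate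
29 | 4-chloro-2-{(2E,4S)-4-hydroxy-3-methyl-5-[(1S,2R,6S)-1,2,6-trimethyl-3-oxocyclohexyl]pent-2-en-1-yl}-5-methylbenzene-1,3-diol | Cc1cc(O)c(C/C=C(\C)[C@@H](O)C[C@@]2(C)[C@@H](C)CCC(=O)[C@@H]2C)c(O)c1Cl | intermediate
30 | 5-chloro-2-hydroxy-3-{(2E,4S)-4-hydroxy-3-methyl-5-[(1S,2R,6S)-1,2,6-trimethyl-3-oxocyclohexyl]pent-2-en-1-yl}-6-methylcyclohexa-2,5-diene-1,4-dione | CC1=C(Cl)C(=O)C(C/C=C(\C)[C@@H](O)C[C@@]2(C)[C@@H](C)CCC(=O)[C@@H]2C)=C(O)C1=O | target

## Step count and risks

Total step count: 17. Longest linear sequence: 11 steps (steps 1–8, then 15, 16 and 17).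

Steps most likely to fail:

1. Step 15. The chlorine-bearing allylic carbon of the unisolated α-chloro boronate may lose its configuration by chloride exchange before the second shift, and borate formation with the hindered neopentylic Grignard reagent may be slow.
   - Fallback (carbonyl chemistry), setting out from 15 and 12 and returning at 28: arylcopper 21 (made as in step 14) is allylated with commercial ethyl (E)-4-bromo-2-methylbut-2-enoate to give ethyl (2E)-4-[3-chloro-2,6-bis(methoxymethoxy)-4-methylphenyl]-2-methylbut-2-enoate F1.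
   - MeNH(OMe)·HCl and i-PrMgCl convert it into (2E)-4-[3-chloro-2,6-bis(methoxymethoxy)-4-methylphenyl]-N-methoxy-N,2-dimethylbut-2-enamide F2.
   - Iodide 12 is exchanged with t-BuLi (Et2O, −78 °C) to {[(6R,7S,8S)-6,7,8-trimethyl-1,4-dioxaspiro[4.5]decan-7-yl]methyl}lithium F3, which adds to F2 and forms the same CH2–C bond at the ketone level, (3E)-5-[3-chloro-2,6-bis(methoxymethoxy)-4-methylphenyl]-3-methyl-1-[(6R,7S,8S)-6,7,8-trimethyl-1,4-dioxaspiro[4.5]decan-7-yl]pent-3-en-2-one F4.
   - Corey–Bakshi–Shibata reduction with (R)-2-methyl-CBS-oxazaborolidine and catecholborane should give 28; the (S)-alcohol is expected if the α-branched alkenyl group acts as the large group.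

2. Step 5. The 1,4-addition to the hindered β,β-disubstituted enone may be sluggish, and the facial selectivity of the enolate methylation may be poor.
   - Fallback, setting out from 6 and returning at 8: Me2CuLi with TMSCl (faster addition, enolate trapped) gives {[(3S,4S)-3-{[dimethyl(phenyl)silyl]methyl}-3,4-dimethylcyclohex-1-en-1-yl]oxy}trimethylsilane F5.
   - Simmons–Smith cyclopropanation (Et2Zn, CH2I2), which responds to sterics alone, should deliver CH2 to the face opposite the silylmethyl group and give {[(1S,4S,5S,6R)-5-{[dimethyl(phenyl)silyl]methyl}-4,5-dimethylbicyclo[4.1.0]heptan-1-yl]oxy}trimethylsilane F6.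
   - K2CO3 in MeOH desilylates F6 and opens the outer cyclopropane bond, so the CH2 becomes the 2-methyl group with the configuration fixed in the cyclopropanation, which gives 8.

3. Step 16. The acid may ionise the allylic alcohol (ether formation, cyclisation onto a free phenol) or epimerise the centre α to the ketone.
   - Fallback, setting out from 28 and returning at 30 (29 is bypassed): the aryl MOM ethers are removed first under nearly neutral conditions (TMSOTf, 2,2′-bipyridyl, CH2Cl2, 0 °C; then water) to give 4-chloro-2-{(2E,4S)-4-hydroxy-3-methyl-5-[(6R,7S,8S)-6,7,8-trimethyl-1,4-dioxaspiro[4.5]decan-7-yl]pent-2-en-1-yl}-5-methylbenzene-1,3-diol F7.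
   - K2[ON(SO3)2] oxidises F7 with the ketal still in place to 5-chloro-2-hydroxy-3-{(2E,4S)-4-hydroxy-3-methyl-5-[(6R,7S,8S)-6,7,8-trimethyl-1,4-dioxaspiro[4.5]decan-7-yl]pent-2-en-1-yl}-6-methylcyclohexa-2,5-diene-1,4-dione F8.
   - The dioxolane is hydrolysed last with PPTS in wet acetone to give 30.

Further compounds
F1 | step 15 | ethyl (2E)-4-[3-chloro-2,6-bis(methoxymethoxy)-4-methylphenyl]-2-methylbut-2-enoate | Cc1cc(OCOC)c(C/C=C(\C)C(=O)OCC)c(OCOC)c1Cl
F2 | step 15 | (2E)-4-[3-chloro-2,6-bis(methoxymethoxy)-4-methylphenyl]-N-methoxy-N,2-dimethylbut-2-enamide | Cc1cc(OCOC)c(C/C=C(\C)C(=O)N(C)OC)c(OCOC)c1Cl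
F3 | step 15 | {[(6R,7S,8S)-6,7,8-trimethyl-1,4-dioxaspiro[4.5]decan-7-yl]methyl}lithium | [Li]C[C@@]1(C)[C@@H](C)CCC2(OCCO2)[C@@H]1C
F4 | step 15 | (3E)-5-[3-chloro-2,6-bis(methoxymethoxy)-4-methylphenyl]-3-methyl-1-[(6R,7S,8S)-6,7,8-trimethyl-1,4-dioxaspiro[4.5]decan-7-yl]pent-3-en-2-one | Cc1cc(OCOC)c(C/C=C(\C)C(=O)C[C@@]2(C)[C@@H](C)CCC3(OCCO3)[C@@H]2C)c(OCOC)c1Cl
F5 | step 5 | {[(3S,4S)-3-{[dimethyl(phenyl)silyl]methyl}-3,4-dimethylcyclohex-1-en-1-yl]oxy}trimethylsilane | C[Si](C)(c1ccccc1)C[C@@]2(C)[C@@H](C)CCC(O[Si](C)(C)C)=C2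
F6 | step 5 | {[(1S,4S,5S,6R)-5-{[dimethyl(phenyl)silyl]methyl}-4,5-dimethylbicyclo[4.1.0]heptan-1-yl]oxy}trimethylsilane | C[Si](C)(c1ccccc1)C[C@@]2(C)[C@@H](C)CC[C@]3(O[Si](C)(C)C)C[C@H]23
F7 | step 16 | 4-chloro-2-{(2E,4S)-4-hydroxy-3-methyl-5-[(6R,7S,8S)-6,7,8-trimethyl-1,4-dioxaspiro[4.5]decan-7-yl]pent-2-en-1-yl}-5-methylbenzene-1,3-diol | Cc1cc(O)c(C/C=C(\C)[C@@H](O)C[C@@]2(C)[C@@H](C)CCC3(OCCO3)[C@@H]2C)c(O)c1Cl
F8 | step 16 | 5-chloro-2-hydroxy-3-{(2E,4S)-4-hydroxy-3-methyl-5-[(6R,7S,8S)-6,7,8-trimethyl-1,4-dioxaspiro[4.5]decan-7-yl]pent-2-en-1-yl}-6-methylcyclohexa-2,5-diene-1,4-dione | CC1=C(Cl)C(=O)C(C/C=C(\C)[C@@H](O)C[C@@]2(C)[C@@H](C)CCC3(OCCO3)[C@@H]2C)=C(O)C1=O
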